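The flavonol is cut across ring C at C4–C3 and O1–C2. C4 sits on C4a next to the O1-bearing C8a, which is the pattern of a salicylaldehyde, and C3 carries oxygen while C2 carries ring B, which is the pattern of an aryl-substituted silyl ynol ether. A rhodium-catalysed oxidative annulation through the formyl C–H bond should join the two in one operation, closing the pyranone with every oxygen of rings A, B and C already in place. The precursors are 2-hydroxy-3,4,6-trimethoxybenzaldehyde and a triisopropylsiloxy alkyne carrying the 2,4-dibenzyloxy-5-methoxyphenyl ring; desilylation and one boron trichloride dealkylation then finish the target.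

Key step: step 9

Remark: the target has no stereocentre, so no step has to control configuration; O-benzylisovanillin is taken as a catalogue compound.

Step 1
Reactants: 1 3,4,5-trimethoxyphenol
Product: 2 1,2,3,5-tetramethoxybenzene
Conditions: MeI, K2CO3, acetone, reflux
Reagents that add atoms: iodomethane, CI
Why: Williamson etherification, in which the potassium phenoxide of 1 attacks iodomethane and no other nucleophilic site competes.

Step 2
Reactants: 2 1,2,3,5-tetramethoxybenzene
Product: 3 2,3,4,6-tetramethoxybenzaldehyde
Conditions: POCl3, DMF, 0 → 60 °C; aqueous work-up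
Reagents that add atoms: N,N-dimethylformamide, CN(C)C=O; water, O
Why: Vilsmeier–Haack formylation, in which the two free ring positions of 2 are equivalent and each is ortho and para to methoxyl groups, so only one aldehyde can form.

Step 3
Reactants: 3 2,3,4,6-tetramethoxybenzaldehyde
Product: 4 2-hydroxy-3,4,6-trimethoxybenzaldehyde
Conditions: BCl3 (1.1 equiv), CH2Cl2, −78 → 0 °C; aqueous work-up
Reagents that add atoms: none
Why: Chelation-controlled Lewis acid O-demethylation, in which boron bound to the formyl oxygen should cleave the C2 methoxyl first because that group is buttressed between the formyl group and the C3 methoxyl and twisted out of conjugation, while one equivalent at low temperature guards against a second cleavage.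

Step 4
Reactants: 5 3-(benzyloxy)-4-methoxybenzaldehyde
Product: 7 3-(benzyloxy)-4-methoxyphenol, via aryl formate 6 (not isolated)
Conditions: mCPBA, CH2Cl2, 0 °C → rt; NaHCO3 wash; then K2CO3 (cat.), MeOH, rt
Reagents that add atoms: 3-chloroperoxybenzoic acid, OOC(=O)c1cccc(Cl)c1
Why: Baeyer–Villiger oxidation of an electron-rich benzaldehyde, in which the aryl group migrates to give the formate, followed by mild methanolysis that leaves the benzyl ether untouched.

Step 5
Reactants: 7 3-(benzyloxy)-4-methoxyphenol
Product: 8 2,4-bis(benzyloxy)-1-methoxybenzene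
Conditions: BnBr, K2CO3, DMF, 60 °C
Reagents that add atoms: benzyl bromide, BrCc1ccccc1
Why: Williamson etherification of the only free phenol by an SN2-reactive benzylic bromide.

Step 6
Reactants: 8 2,4-bis(benzyloxy)-1-methoxybenzene
Product: 9 2,4-bis(benzyloxy)-5-methoxybenzaldehyde
Conditions: POCl3, DMF, 0 → 70 °C; aqueous work-up
Reagents that add atoms: N,N-dimethylformamide, CN(C)C=O; water, O
Why: Vilsmeier–Haack formylation, which should go to C5 of 8 because that carbon is ortho to one benzyloxy group and para to the other, whereas the equally activated C3 is blocked between two benzyloxy groups, as in the formylation of 1,2,4-trialkoxybenzenes.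

Step 7
Reactants: 9 2,4-bis(benzyloxy)-5-methoxybenzaldehyde
Product: 10 1,5-bis(benzyloxy)-2-ethynyl-4-methoxybenzene
Conditions: dimethyl (1-diazo-2-oxopropyl)phosphonate, K2CO3, MeOH/THF, rt
Reagents that add atoms: dimethyl (1-diazo-2-oxopropyl)phosphonate, COP(=O)(OC)C(=[N+]=[N-])C(C)=O
Why: Seyferth–Gilbert homologation in its Ohira–Bestmann form, in which the diazomethylphosphonate anion adds to the non-enolisable aldehyde and the resulting diazoalkene loses N2 and undergoes a 1,2-hydride shift to the terminal alkyne under mild base.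

Step 8
Reactants: 10 1,5-bis(benzyloxy)-2-ethynyl-4-methoxybenzene
Product: 13 ({[2,4-bis(benzyloxy)-5-methoxyphenyl]ethynyl}oxy)tri(propan-2-yl)silane, via lithium acetylide 11 (not isolated), via lithium ynolate 12 (not isolated)
Conditions: n-BuLi, THF, −78 °C; t-BuOOLi (from t-BuOOH and LiHMDS), −78 → 0 °C; then TIPSOTf, −78 °C; cold aq. NaHCO3 work-up, Et3N-deactivated silica
Reagents that add atoms: tert-butyl hydroperoxide, CC(C)(C)OO; triisopropylsilyl trifluoromethanesulfonate, CC(C)[Si](OS(=O)(=O)C(F)(F)F)(C(C)C)C(C)C
Why: Electrophilic oxygenation of a lithium acetylide by lithium tert-butyl peroxide, in which the acetylide attacks the peroxide oxygen and expels tert-butoxide to give the ynolate, followed by O-silylation with a hard, bulky silyl triflate.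

Step 9
Reactants: 4 2-hydroxy-3,4,6-trimethoxybenzaldehyde; 13 ({[2,4-bis(benzyloxy)-5-methoxyphenyl]ethynyl}oxy)tri(propan-2-yl)silane
Product: 14 2-[2,4-bis(benzyloxy)-5-methoxyphenyl]-5,7,8-trimethoxy-3-[(triisopropylsilyl)oxy]-4H-chromen-4-one
Conditions: [Cp*RhCl2]2 (5 mol %), CsOAc (20 mol %), anhydrous Cu(OAc)2 (2.2 equiv), Na2CO3 (2.5 equiv), 4 Å MS, PhCl, 80 °C, argon; 4 pre-stirred with the metal salts, then 13 (1.5 equiv) added over 6 h by syringe pump
Reagents that add atoms: none
Why: Proposed new method: the phenoxide of 4 binds trivalent rhodium and steers acetate-assisted cleavage of the formyl C–H bond to a five-membered acyl rhodacycle; alkyne 13 then inserts into the Rh–acyl bond, and C–O reductive elimination from the seven-membered oxa-rhodacycle releases 14 and monovalent rhodium, which Cu(OAc)2 returns to the trivalent state. The closest known reaction type is the rhodium-catalysed oxidative annulation of salicylaldehydes with internal diaryl or aryl alkyl alkynes to 2,3-disubstituted chromones, in which silyl ynol ethers have not served as the alkyne partner. Ring C closes as a formal [4+2] annulation, with O1–C8a–C4a–C4 coming from 4 and C2–C3 from 13, and the O1–C2 bond is made last by reductive elimination. No stereocentre is formed. The step needs one insertion regiochemistry, acyl carbon to the oxygen-bearing alkyne carbon and rhodium to the aryl-bearing one, and both the ketene-like polarisation of the ynol ether and the usual preference for an aryl group next to the metal point that way. The acid-labile ynol ether is shielded by turning the phenol into its metal phenoxide before the alkyne arrives, by buffering the liberated acetic acid with carbonate and sieves, by slow addition, and by a temperature below that of silyl migration to the silylketene.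

Step 10
Reactants: 14 2-[2,4-bis(benzyloxy)-5-methoxyphenyl]-5,7,8-trimethoxy-3-[(triisopropylsilyl)oxy]-4H-chromen-4-one
Product: 15 2-[2,4-bis(benzyloxy)-5-methoxyphenyl]-3-hydroxy-5,7,8-trimethoxy-4H-chromen-4-one
Conditions: TBAF, AcOH, THF, 0 °C
Reagents that add atoms: none
Why: Fluoride-mediated desilylation of an enol-type silyl ether, driven by the strong Si–F bond, with acetic acid buffering so that the benzyl ethers and the chromone ring stay intact.

Step 11
Reactants: 15 2-[2,4-bis(benzyloxy)-5-methoxyphenyl]-3-hydroxy-5,7,8-trimethoxy-4H-chromen-4-one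
Product: 16 2-(2,4-dihydroxy-5-methoxyphenyl)-3,5-dihydroxy-7,8-dimethoxy-4H-chromen-4-one
Conditions: BCl3 (excess), C6HMe5, CH2Cl2, −78 → 0 °C; MeOH and aq. HCl work-up
Reagents that add atoms: none
Why: Lewis acid ether cleavage, in which BCl3 should remove both aryl benzyl groups at low temperature while pentamethylbenzene traps the benzyl cations, and on warming the boron chelated to the C4 carbonyl should cleave only the peri C5 methoxyl because the C7, C8 and C5' methoxyls lack that chelation.

Compound list
1 | 3,4,5-trimethoxyphenol | COc1cc(O)cc(OC)c1OC | starting material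
2 | 1,2,3,5-tetramethoxybenzene | COc1cc(OC)c(OC)c(OC)c1 | intermediate
3 | 2,3,4,6-tetramethoxybenzaldehyde | COc1cc(OC)c(C=O)c(OC)c1OC | intermediate
4 | 2-hydroxy-3,4,6-trimethoxybenzaldehyde | COc1cc(OC)c(C=O)c(O)c1OC | intermediate
5 | 3-(benzyloxy)-4-methoxybenzaldehyde | COc1ccc(C=O)cc1OCc1ccccc1 | starting material
6 | 3-(benzyloxy)-4-methoxyphenyl formate | COc1ccc(OC=O)cc1OCc1ccccc1 | intermediate
7 | 3-(benzyloxy)-4-methoxyphenol | COc1ccc(O)cc1OCc1ccccc1 | intermediate
8 | 2,4-bis(benzyloxy)-1-methoxybenzene | COc1ccc(OCc2ccccc2)cc1OCc1ccccc1 | intermediate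
9 | 2,4-bis(benzyloxy)-5-methoxybenzaldehyde | COc1cc(C=O)c(OCc2ccccc2)cc1OCc1ccccc1 | intermediate
10 | 1,5-bis(benzyloxy)-2-ethynyl-4-methoxybenzene | COc1cc(C#C)c(OCc2ccccc2)cc1OCc1ccccc1 | intermediate
11 | lithium [2,4-bis(benzyloxy)-5-methoxyphenyl]acetylide | [Li]C#Cc1cc(OC)c(OCc2ccccc2)cc1OCc1ccccc1 | intermediate
12 | lithium 2-[2,4-bis(benzyloxy)-5-methoxyphenyl]ethynolate | [Li]OC#Cc1cc(OC)c(OCc2ccccc2)cc1OCc1ccccc1 | intermediate
13 | ({[2,4-bis(benzyloxy)-5-methoxyphenyl]ethynyl}oxy)tri(propan-2-yl)silane | COc1cc(C#CO[Si](C(C)C)(C(C)C)C(C)C)c(OCc2ccccc2)cc1OCc1ccccc1 | intermediate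
14 | 2-[2,4-bis(benzyloxy)-5-methoxyphenyl]-5,7,8-trimethoxy-3-[(triisopropylsilyl)oxy]-4H-chromen-4-one | COc1cc(-c2oc3c(OC)c(OC)cc(OC)c3c(=O)c2O[Si](C(C)C)(C(C)C)C(C)C)c(OCc2ccccc2)cc1OCc1ccccc1 | intermediate
15 | 2-[2,4-bis(benzyloxy)-5-methoxyphenyl]-3-hydroxy-5,7,8-trimethoxy-4H-chromen-4-one | COc1cc(-c2oc3c(OC)c(OC)cc(OC)c3c(=O)c2O)c(OCc2ccccc2)cc1OCc1ccccc1 | intermediate
16 | 2-(2,4-dihydroxy-5-methoxyphenyl)-3,5-dihydroxy-7,8-dimethoxy-4H-chromen-4-one | COc1cc(-c2oc3c(OC)c(OC)cc(O)c3c(=O)c2O)c(O)cc1O | target

Total step count: 11. Longest linear sequence: 8 steps (steps 4 to 11, from 5).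

Steps most likely to fail

Step 9. The ynol ether may be consumed before insertion: by protonation by the phenol or by acetic acid with capture as an aryl ester, by silyl migration to the silylketene, or by addition to the aldehyde carbonyl. The acylrhodium may also lose carbon monoxide. The fallback uses known chemistry, sets out from 2 and 9, and comes back at 15. Friedel–Crafts acetylation of 2 (AcCl, AlCl3, CH2Cl2), which is accompanied by loss of the crowded ortho methyl group, would give 1-(2-hydroxy-3,4,6-trimethoxyphenyl)ethanone F1. Claisen–Schmidt condensation of F1 with aldehyde 9 (KOH, EtOH, rt) would give (E)-3-[2,4-bis(benzyloxy)-5-methoxyphenyl]-1-(2-hydroxy-3,4,6-trimethoxyphenyl)prop-2-en-1-one F2. Oxidative cyclisation with catalytic I2 in DMSO at 120 °C would give 2-[2,4-bis(benzyloxy)-5-methoxyphenyl]-5,7,8-trimethoxy-4H-chromen-4-one F3. Epoxidation of the C2–C3 double bond of F3 with dimethyldioxirane (acetone/CH2Cl2, 0 °C), then opening of the epoxide with a trace of TsOH, would give flavonol 15.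

Step 8. Oxygen transfer to the acetylide may stall, silylation may occur on carbon to give the silylketene, or the ynol ether may hydrolyse during isolation. The fallback sets out from 9 and comes back at 13, without the alkyne or the peroxide. Pinnick oxidation of 9 (NaClO2, NaH2PO4, 2-methyl-2-butene, t-BuOH/H2O) would give 2,4-bis(benzyloxy)-5-methoxybenzoic acid F4. Methylation (MeI, K2CO3, DMF) would give methyl 2,4-bis(benzyloxy)-5-methoxybenzoate F5. Kowalski homologation of F5 (CH2Br2, LiTMP, THF, −78 °C; then n-BuLi, −78 → 0 °C) would give lithium ynolate 12 by carbenoid rearrangement, and TIPSCl would silylate it on oxygen to 13.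

Step 11. Cleavage of the C5 methoxyl may stop once the 3-oxygen is tied up as a boron chelate, a second methoxyl may be cleaved, or ring B may be benzylated on carbon if cation trapping is incomplete. The fallback sets out from 15 and comes back at 16, separating the two cleavages. Hydrogenolysis of 15 (H2, 10% Pd/C, EtOAc/MeOH, rt) would give 2-(2,4-dihydroxy-5-methoxyphenyl)-3-hydroxy-5,7,8-trimethoxy-4H-chromen-4-one F6. Chelation-controlled demethylation of the C5 methoxyl of F6 with AlCl3 in MeCN at 60 °C would then give 16.

Further compounds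
F1 | step 9 | 1-(2-hydroxy-3,4,6-trimethoxyphenyl)ethanone | CC(=O)c1c(O)c(OC)c(OC)cc1OC
F2 | step 9 | (E)-3-[2,4-bis(benzyloxy)-5-methoxyphenyl]-1-(2-hydroxy-3,4,6-trimethoxyphenyl)prop-2-en-1-one | COc1cc(/C=C/C(=O)c2c(O)c(OC)c(OC)cc2OC)c(OCc2ccccc2)cc1OCc1ccccc1
F3 | step 9 | 2-[2,4-bis(benzyloxy)-5-methoxyphenyl]-5,7,8-trimethoxy-4H-chromen-4-one | COc1cc(-c2cc(=O)c3c(OC)cc(OC)c(OC)c3o2)c(OCc2ccccc2)cc1OCc1ccccc1
F4 | step 8 | 2,4-bis(benzyloxy)-5-methoxybenzoic acid | COc1cc(C(=O)O)c(OCc2ccccc2)cc1OCc1ccccc1
F5 | step 8 | methyl 2,4-bis(benzyloxy)-5-methoxybenzoate | COC(=O)c1cc(OC)c(OCc2ccccc2)cc1OCc1ccccc1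
F6 | step 11 | 2-(2,4-dihydroxy-5-methoxyphenyl)-3-hydroxy-5,7,8-trimethoxy-4H-chromen-4-one | COc1cc(-c2oc3c(OC)c(OC)cc(OC)c3c(=O)c2O)c(O)cc1O
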